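**Retrosynthetic overview**

1. Numbering: atoms carry the locants of the target SMILES order (C1 and C28 are the methyls). Ring A = C5/C6/C7/C9/C11/C12, ring B = C16/C17/C18/C20/C22/C23, ring C = pyran O3/C2/C14/C6/C5/C4, ring D = pyran O26/C27/C15/C16/C17/C25, ring E = carbocycle C4/C5/C6/C14/C15/C16/C17/C25.
2. Feature: C4 and C25 are bonded to each other, and each carries one pyran oxygen (O3, O26) and one ring carbon (C5, C17) lying ortho to the C14/C15 attachment, so C4–C25 is a glyoxal unit. Cutting O3–C4, C4–C5, O26–C25 and C25–C17 removes it and opens rings C, D and E together.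
3. Before that cut, rings A and B are taken back to benzene rings: oxiranes and C12/C18 carbinols from quinone monoketals, these from para-methoxyphenols (OMe at C7/C23, O-allyl at C12/C18).
4. The open-chain C2-symmetric diol comes from the C14–C15 bond (oxidative homocoupling of an arylacetyl imide on a chiral oxazolidinone) and the C2/C27 carbinols (oxazaborolidine reduction of the bis(methyl ketone)).
5. Forward ring order: ring C, then rings D and E in the same operation, then dearomatisation of rings A and B and closure of the two oxiranes.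

Key step: step 8

Assumptions (chemistry): 2-(5-bromo-2-methoxyphenyl)acetic acid is taken as a catalogue compound. In step 11 the cinchonidine-derived ammonium salt is assumed to deliver the peroxide to the ring faces opposite the C4–C25 and C14–C15 bonds; if the sense is the reverse, N-benzylcinchoninium chloride takes its place.

**Route**

Step 1
Reactants: 1 2-(5-bromo-2-methoxyphenyl)acetic acid
Product: 2 2-(5-hydroxy-2-methoxyphenyl)acetic acid
Conditions: KOH, Pd2(dba)3 (cat.), 2-di-tert-butylphosphino-2',4',6'-triisopropylbiphenyl (cat.), 1,4-dioxane/H2O, 100 °C; then aq. HCl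
Reagents that add atoms: potassium hydroxide [K+].[OH-]
Why: Buchwald–Hartwig-type C–O coupling of an aryl bromide with hydroxide, in which oxidative addition, bromide/hydroxide exchange and C–O reductive elimination from the bulky biarylphosphine complex give the phenol para to the methoxy group; no stereocentre is formed.

Step 2
Reactants: 2 2-(5-hydroxy-2-methoxyphenyl)acetic acid; 3 allyl bromide
Product: 5 2-(5-allyloxy-2-methoxyphenyl)acetic acid, via allyl 2-(5-allyloxy-2-methoxyphenyl)acetate 4 (not isolated)
Conditions: 3 (2.5 equiv), K2CO3, DMF, rt; then LiOH, THF/H2O, rt; then aq. HCl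
Reagents that add atoms: allyl bromide C=CCBr (compound 3); lithium hydroxide [Li+].[OH-]
Why: Williamson O-allylation of the phenoxide (the carboxylate is allylated too) followed by saponification of the allyl ester returns the acid with only the phenol oxygen allylated; no stereocentre is formed.

Step 3
Reactants: 5 2-(5-allyloxy-2-methoxyphenyl)acetic acid; 6 (S)-4-benzyl-2-oxazolidinone
Product: 8 (S)-3-[2-(5-allyloxy-2-methoxyphenyl)acetyl]-4-benzyloxazolidin-2-one, via 2-(5-allyloxy-2-methoxyphenyl)acetic pivalic anhydride 7 (not isolated)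
Conditions: Me3CCOCl, Et3N, THF, −20 °C; then 6, LiCl, −20 °C to rt
Reagents that add atoms: none
Why: N-acylation of the oxazolidinone through the pivaloyl mixed anhydride, where the LiCl/amine system activates the oxazolidinone and attack goes to the less hindered arylacetyl carbonyl; the auxiliary stereocentre is untouched.

Step 4
Reactants: 8 (S)-3-[2-(5-allyloxy-2-methoxyphenyl)acetyl]-4-benzyloxazolidin-2-one (two molecules)
Product: 10 (2S,3S)-2,3-bis(5-allyloxy-2-methoxyphenyl)-1,4-bis[(S)-4-benzyl-2-oxooxazolidin-3-yl]butane-1,4-dione, via lithium Z-enolate of the imide 9 (not isolated)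
Conditions: LiN(SiMe3)2, THF, −78 °C; then CuCl2, DMF, −78 °C to rt
Reagents that add atoms: none
Why: Oxidative enolate homocoupling, in which the chelated lithium Z-enolate is oxidised by divalent copper and the two α-carbons join through the enolate faces anti to the benzyl groups, setting C14 and C15 both S in the C2-symmetric dimer.

Step 5
Reactants: 10 (2S,3S)-bis(imide)
Product: 11 S,S'-diethyl (2S,3S)-2,3-bis(5-allyloxy-2-methoxyphenyl)butanebis(thioate)
Conditions: EtSH, n-BuLi, THF, 0 °C; aq. NH4Cl
Reagents that add atoms: ethanethiol CCS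
Why: Thiolate cleavage of N-acyl oxazolidinones, in which the soft, weakly basic lithium ethanethiolate attacks only the exocyclic carbonyls and releases the auxiliary without epimerising the α-aryl centres C14 and C15.

Step 6
Reactants: 11 bis(S-ethyl thioester)
Product: 12 (3S,4S)-3,4-bis(5-allyloxy-2-methoxyphenyl)hexane-2,5-dione
Conditions: Me2CuLi, Et2O, −78 °C; aq. NH4Cl
Reagents that add atoms: lithium dimethylcuprate [Li+].C[Cu-]C
Why: Ketone synthesis from thioesters with a Gilman cuprate, in which each acyl group takes one methyl at low temperature and the ketone formed neither reacts further nor enolises, so C14 and C15 keep their configuration.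

Step 7
Reactants: 12 (3S,4S)-diketone
Product: 13 (2R,3S,4S,5R)-3,4-bis(5-allyloxy-2-methoxyphenyl)hexane-2,5-diol
Conditions: (S)-2-methyl-CBS-oxazaborolidine [(S)-1-methyl-3,3-diphenyltetrahydro-1H,3H-pyrrolo[1,2-c][1,3,2]oxazaborole] (0.4 equiv), catecholborane, PhMe, −78 to −40 °C; MeOH; aq. NaOH
Reagents that add atoms: none
Why: Corey–Bakshi–Shibata reduction, in which the (S)-oxazaborolidine treats methyl as the small and the α-aryl-branched carbon as the large ketone substituent and delivers hydride to give the R carbinols at C2 and C27, the sense that Felkin–Anh attack anti to the α-aryl group also predicts, while catecholborane at low temperature leaves the allyl ethers alone.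

Step 8
Reactants: 13 (2R,3S,4S,5R)-diol; 14 glyoxal bis(dimethyl acetal) (1,1,2,2-tetramethoxyethane)
Product: 16 (2R,4S,14S,15S,25S,27R)-arene-level dioxatricycle (two 8-allyloxy-5-methoxy-3-methylisochroman units joined 1,1' through C4–C25 and 4,4' through C14–C15), via monocyclised isochroman dimethyl acetal 15 (not isolated)
Conditions: 14 (1.1 equiv), BF3·OEt2, CH2Cl2 (high dilution), 0 °C to rt
Reagents that add atoms: none
Why: Proposed new method: BF3 promotes exchange of one acetal carbon of 14 onto the C2 hydroxyl and ionisation to the oxocarbenium ion O3=C4, which arene carbon C5 (ortho to the allyloxy group) attacks in a 6-endo-trig Friedel–Crafts closure of ring C (intermediate 15); the second acetal carbon then exchanges onto the C27 hydroxyl, ionises to O26=C25 and is attacked by C17, closing ring D (6-endo-trig) and with the same C25–C17 bond ring E (8-exo-trig). The closest known reaction type is the oxa-Pictet–Spengler cyclisation of 1-(2,5-dialkoxyphenyl)propan-2-ols with aldehyde acetals under BF3·OEt2, and what is not precedented is the use of both carbons of one glyoxal acetal so that the second closure is a bridging one. The new centres C4 and C25 are set by the cage: a tricycle can form only if the C4–C25 bond is cis to the C14–C15 bond on both pyran rings, which with 14S,15S means 4S,25S and puts each acetal carbon trans to the neighbouring methyl group. The step therefore needs the first closure to deliver, or to be able to reach, the C4 epimer with C25 cis to C15; the peri contact between C15 and the C7 methoxy group pushes C15 and with it the trans C2 methyl group into pseudo-axial positions, so that entry of the C25 branch syn to that methyl would cost a 1,3-diaxial contact and the required epimer should be favoured. A C4 epimer that cannot bridge is not lost, since it can return through the enol ether C4=C25 (loss of H4 from the C25 oxocarbenium ion) or through Lewis-acid reopening of the o-alkoxybenzylic C4–O3 bond, and only the closable isomer is drained irreversibly by rearomatisation. Site selectivity on the arenes is secured by the tethers, C5 and C17 being the only free positions ortho to the side chain, and high dilution keeps the second closure ahead of intermolecular acetal exchange.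

Step 9
Reactants: 16 bis(allyl ether) tricycle
Product: 17 (2R,4S,14S,15S,25S,27R)-bis-phenol (as 16 with OH at C12 and C18)
Conditions: Pd(PPh3)4 (cat.), morpholine, THF, rt
Reagents that add atoms: none
Why: Tsuji–Trost deallylation, in which zerovalent palladium ionises each aryl allyl ether to a π-allyl complex that morpholine captures, freeing the two phenols while the benzylic pyran ethers and the six stereocentres are untouched.

Step 10
Reactants: 17 bis-phenol
Product: 18 bis(quinone monoketal): rings A and B as 4,4-dimethoxycyclohexa-2,5-dienones (C12=O and C18=O, C7(OMe)2 and C23(OMe)2, C9=C11 and C20=C22, C5=C6 and C16=C17), cage (2R,4S,14S,15S,25S,27R)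
Conditions: PhI(OAc)2, MeOH, 0 °C
Reagents that add atoms: methanol CO
Why: Hypervalent-iodine oxidative dearomatisation of a para-methoxyphenol in methanol, in which the oxidised phenol is trapped by methanol at the methoxy-bearing carbon (C7, C23) to give the para-quinone monoketal; no stereocentre is formed.

Step 11
Reactants: 18 bis(quinone monoketal)
Product: 19 bis-epoxide: oxiranes C9–O10–C11 and C20–O21–C22 (9R,11S,20S,22R), otherwise as 18
Conditions: tBuOOH, N-benzylcinchonidinium chloride (cat.), aq. NaOH, PhMe, 0 °C to rt
Reagents that add atoms: tert-butyl hydroperoxide CC(C)(C)OO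
Why: Weitz–Scheffer nucleophilic epoxidation under chiral phase-transfer catalysis, in which the hydroperoxide anion paired with the cinchonidinium cation adds to the β-carbons C9 and C22 of the disubstituted enone bonds (the tetrasubstituted C5=C6 and C16=C17 bonds are inert) and the catalyst, not the only weakly biasing remote cage, places both oxirane oxygens on the ring faces opposite the C4–C25 and C14–C15 bonds.

Step 12
Reactants: 19 bis-epoxide
Product: 20 bis(epoxy alcohol) bis(dimethyl ketal): C12–OH and C18–OH (12S,18S), oxiranes (9R,11R,20R,22R), C7 and C23 still as dimethyl ketals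
Conditions: iBu2AlH, THF, −78 °C; aq. potassium sodium tartrate
Reagents that add atoms: none
Why: 1,2-Reduction of the α,β-epoxy enones by iBu2AlH, in which aluminium bound to the oxirane oxygen delivers hydride to C12 and C18 from the epoxide face, which is also the face away from the C4–C25 bond, giving the carbinols anti to the oxiranes.

Step 13
Reactants: 20 bis(epoxy alcohol) bis(dimethyl ketal)
Product: 21 epoxytwinol A (2R,4S,9R,11R,12S,14S,15S,18S,20R,22R,25S,27R)
Conditions: TsOH·H2O (cat.), acetone/H2O, 0 °C to rt
Reagents that add atoms: water O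
Why: Acid-catalysed hydrolysis of the two allylic dimethyl ketals through oxocarbenium ions unveils the C7 and C23 enone carbonyls under conditions mild enough to spare the oxiranes; no stereocentre is touched.

**Compound list**

1 | 2-(5-bromo-2-methoxyphenyl)acetic acid | COc1ccc(Br)cc1CC(=O)O | starting material
2 | 2-(5-hydroxy-2-methoxyphenyl)acetic acid | COc1ccc(O)cc1CC(=O)O | intermediate
3 | allyl bromide | C=CCBr | starting material
4 | allyl 2-(5-allyloxy-2-methoxyphenyl)acetate | COc1ccc(OCC=C)cc1CC(=O)OCC=C | intermediate
5 | 2-(5-allyloxy-2-methoxyphenyl)acetic acid | COc1ccc(OCC=C)cc1CC(=O)O | intermediate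
6 | (S)-4-benzyl-2-oxazolidinone | O=C1N[C@@H](Cc2ccccc2)CO1 | starting material
7 | 2-(5-allyloxy-2-methoxyphenyl)acetic pivalic anhydride | COc1ccc(OCC=C)cc1CC(=O)OC(=O)C(C)(C)C | intermediate
8 | (S)-3-[2-(5-allyloxy-2-methoxyphenyl)acetyl]-4-benzyloxazolidin-2-one | COc1ccc(OCC=C)cc1CC(=O)N1[C@@H](Cc2ccccc2)COC1=O | intermediate
9 | lithium Z-enolate of imide 8 | [Li+].COc1ccc(OCC=C)cc1/C=C(\[O-])N1[C@@H](Cc2ccccc2)COC1=O | intermediate
10 | (2S,3S)-2,3-bis(5-allyloxy-2-methoxyphenyl)-1,4-bis[(S)-4-benzyl-2-oxooxazolidin-3-yl]butane-1,4-dione | O=C1OC[C@H](Cc2ccccc2)N1C(=O)[C@H](c1cc(OCC=C)ccc1OC)[C@@H](c1cc(OCC=C)ccc1OC)C(=O)N1[C@@H](Cc2ccccc2)COC1=O | intermediate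
11 | S,S'-diethyl (2S,3S)-2,3-bis(5-allyloxy-2-methoxyphenyl)butanebis(thioate) | CCSC(=O)[C@H](c1cc(OCC=C)ccc1OC)[C@@H](c1cc(OCC=C)ccc1OC)C(=O)SCC | intermediate
12 | (3S,4S)-3,4-bis(5-allyloxy-2-methoxyphenyl)hexane-2,5-dione | CC(=O)[C@H](c1cc(OCC=C)ccc1OC)[C@@H](c1cc(OCC=C)ccc1OC)C(C)=O | intermediate
13 | (2R,3S,4S,5R)-3,4-bis(5-allyloxy-2-methoxyphenyl)hexane-2,5-diol | C[C@@H](O)[C@H](c1cc(OCC=C)ccc1OC)[C@@H](c1cc(OCC=C)ccc1OC)[C@@H](C)O | intermediate
14 | glyoxal bis(dimethyl acetal) (1,1,2,2-tetramethoxyethane) | COC(OC)C(OC)OC | starting material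
15 | (1S,3R,4S)-8-allyloxy-1-(dimethoxymethyl)-5-methoxy-3-methylisochroman bearing at C4 the (1S,2R)-1-(5-allyloxy-2-methoxyphenyl)-2-hydroxypropyl group | C[C@H]1O[C@H](C(OC)OC)c2c(c(OC)ccc2OCC=C)[C@@H]1[C@@H](c1cc(OCC=C)ccc1OC)[C@@H](C)O | intermediate
16 | (2R,4S,14S,15S,25S,27R)-arene-level dioxatricycle, OMe at C7/C23, O-allyl at C12/C18 | C[C@H]1O[C@H]2c3c(c(OC)ccc3OCC=C)[C@@H]1[C@H]1c3c(c(OCC=C)ccc3OC)[C@@H]2O[C@@H]1C | intermediate
17 | (2R,4S,14S,15S,25S,27R)-bis-phenol, OMe at C7/C23, OH at C12/C18 | C[C@H]1O[C@H]2c3c(c(OC)ccc3O)[C@@H]1[C@H]1c3c(c(O)ccc3OC)[C@@H]2O[C@@H]1C | intermediate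
18 | bis(quinone monoketal), C12=O/C18=O, C7(OMe)2/C23(OMe)2 | C[C@H]1O[C@H]2C3=C(C(OC)(OC)C=CC3=O)[C@@H]1[C@H]1C3=C(C(=O)C=CC3(OC)OC)[C@@H]2O[C@@H]1C | intermediate
19 | bis-epoxide of 18 (9R,11S,20S,22R) | C[C@H]1O[C@H]2C3=C(C(OC)(OC)[C@@H]4O[C@@H]4C3=O)[C@@H]1[C@H]1C3=C(C(=O)[C@H]4O[C@H]4C3(OC)OC)[C@@H]2O[C@@H]1C | intermediate
20 | bis(epoxy alcohol) bis(dimethyl ketal) (9R,11R,12S,18S,20R,22R) | C[C@H]1O[C@H]2C3=C(C(OC)(OC)[C@@H]4O[C@@H]4[C@H]3O)[C@@H]1[C@H]1C3=C([C@H](O)[C@H]4O[C@H]4C3(OC)OC)[C@@H]2O[C@@H]1C | intermediate
21 | epoxytwinol A | C[C@H]1O[C@H]2C3=C(C(=O)[C@@H]4O[C@@H]4[C@H]3O)[C@@H]1[C@H]1C3=C([C@H](O)[C@H]4O[C@H]4C3=O)[C@@H]2O[C@@H]1C | target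

**Step count and risks**

Total steps: 13. Longest linear sequence: 13 steps (1 to 21).

Steps most likely to fail:

Step 8 (labelled step). The bridging second closure may lose to intermolecular acetal exchange and oligomerisation, or the first closure may deliver the C4 epimer that cannot bridge and fail to equilibrate. The fallback sets out from 13 and returns at 16; it alkylates the same two arene carbons with a one-carbon unit first and makes the C4–C25 bond afterwards by ketyl coupling. Diol 13 with dimethoxymethane and BF3·OEt2 undergoes two ordinary oxa-Pictet–Spengler closures to the 4,4'-linked bis(isochroman) F1, in which C4 and C25 are CH2 groups and no new stereocentre arises. DDQ in wet CH2Cl2 oxidises both benzylic ether carbons to the bis(lactol) F2, which is in equilibrium with the hydroxy dialdehyde. SmI2 in THF couples the two aryl aldehyde carbons (pinacol coupling) and closes ring E to the tetraol F3. TsOH in CH2Cl2 then ionises the two o-alkoxybenzylic carbinols, and the C2 and C27 hydroxyls close rings C and D. As in the main route the cage admits only the 4S,25S arrangement, so the configuration of the diol in F3 does not matter, and the product is 16.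

Step 11. Facial discrimination at the remote C9=C11 and C20=C22 bonds may be weak or reversed, which would give diastereomeric bis-epoxides. The fallback sets out from 18 and returns at 21; it replaces catalyst control by a covalently bound auxiliary. Transketalisation of 18 with (2S,4S)-pentane-2,4-diol (pyridinium p-toluenesulfonate, benzene, removal of MeOH) gives the bis(dioxane ketal) F4, in which the ring methyl groups differentiate the two faces of the neighbouring β-carbons. tBuOOH with 1,8-diazabicyclo[5.4.0]undec-7-ene then gives the bis-epoxide F5, iBu2AlH at −78 °C gives the anti bis(epoxy alcohol) F6, and aqueous HF in MeCN removes the dioxane ketals to give 21. The (2S,4S) diol is taken here; its antipode serves if the auxiliary's face preference is the other one.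

Step 7. The intrinsic face preference of the α-stereocentres may oppose the catalyst, so that C2 and C27 form with the wrong configuration or as mixtures. The fallback sets out from 11 and returns at 13; it exchanges the roles of hydride and methyl. iBu2AlH in toluene at −78 °C reduces both thioesters to the dialdehyde F7, which is used at once, and MeMgBr in THF at −78 °C adds to both aldehyde groups. Because methyl is now the nucleophile and hydrogen the carbonyl substituent, the same substrate bias that gives the wrong carbinol epimers in the ketone reduction should here lead to the 2R,27R diol 13.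

**Further compounds**

F1 | step 8 | (3R,3'R,4S,4'S)-4,4'-bi(8-allyloxy-5-methoxy-3-methylisochroman) | C[C@H]1OCc2c(c(OC)ccc2OCC=C)[C@@H]1[C@H]1c2c(c(OCC=C)ccc2OC)CO[C@@H]1C
F2 | step 8 | bis(lactol) of F1, OH at C4 and C25 (anomer mixture) | C[C@H]1OC(O)c2c(c(OC)ccc2OCC=C)[C@@H]1[C@H]1c2c(c(OCC=C)ccc2OC)C(O)O[C@@H]1C
F3 | step 8 | pinacol tetraol: ring E closed with C4–OH and C25–OH, C2 and C27 hydroxyls free (14S,15S,2R,27R) | C[C@@H](O)[C@@H]1c2c(OC)ccc(OCC=C)c2C(O)C(O)c2c(OCC=C)ccc(OC)c2[C@H]1[C@@H](C)O
F4 | step 11 | bis(quinone monoketal) with (4S,6S)-4,6-dimethyl-1,3-dioxane ketals at C7 and C23 | C[C@H]1O[C@H]2C3=C(C4(O[C@@H](C)C[C@H](C)O4)C=CC3=O)[C@@H]1[C@H]1C3=C(C(=O)C=CC34O[C@@H](C)C[C@H](C)O4)[C@@H]2O[C@@H]1C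
F5 | step 11 | bis-epoxide of F4 | C[C@H]1O[C@H]2C3=C(C4(O[C@@H](C)C[C@H](C)O4)[C@@H]5O[C@@H]5C3=O)[C@@H]1[C@H]1C3=C(C(=O)[C@H]5O[C@H]5C34O[C@@H](C)C[C@H](C)O4)[C@@H]2O[C@@H]1C
F6 | step 11 | bis(epoxy alcohol) of F5, C12–OH and C18–OH anti to the oxiranes | C[C@H]1O[C@H]2C3=C(C4(O[C@@H](C)C[C@H](C)O4)[C@@H]5O[C@@H]5[C@H]3O)[C@@H]1[C@H]1C3=C([C@H](O)[C@H]5O[C@H]5C34O[C@@H](C)C[C@H](C)O4)[C@@H]2O[C@@H]1C
F7 | step 7 | (2S,3S)-2,3-bis(5-allyloxy-2-methoxyphenyl)butanedial | O=C[C@H](c1cc(OCC=C)ccc1OC)[C@@H](c1cc(OCC=C)ccc1OC)C=O
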